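**Retrosynthetic overview**
1. Target (3R,4R)-lactone ⇒ its bis(benzyl) ether by hydrogenolysis ⇒ C3–CH2Ar disconnection (enolate alkylation anti to the C4 substituent) to (R)-β-[3,4-bis(benzyloxy)benzyl]-γ-butyrolactone and 3,4-dimethoxybenzyl bromide.
2. Feature used: in the lactone ring O1–C2(=O)–C3–C4–C5, once the C3 benzyl group is removed, C3 and C5 are both CH2 groups flanking C4. The ring is then the oxygen-insertion product of a mirror-symmetric 3-benzylcyclobutanone (carbons C2, C3, C4, C5), and C4 becomes the only stereocentre when O1 is placed into one of the two CH2–C(=O) bonds (O1–C5 bond).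
3. The cyclobutanone ⇒ [2+2] cycloaddition of dichloroketene to the allyl group of O,O-dibenzyl 4-allylcatechol, then reductive dechlorination.
4. Ring order: cyclobutane first (step 2), expanded to the γ-lactone (step 4); both arenes are bought.

Key step: step 4

Assumption: the sense of induction of the scandium/N,N'-dioxide catalyst is not predicted here; the ligand antipode (from (S)- or (R)-pipecolic acid) that delivers the (R)-lactone in step 4 is the one used, to be assigned by chiral HPLC and optical rotation of that lactone.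

**Step 1**
Reactants: 1 4-allylbenzene-1,2-diol; 2 benzyl bromide
Product: 3 4-allyl-1,2-bis(benzyloxy)benzene
Conditions: BnBr (2.2 equiv), K2CO3, DMF, 25 → 60 °C, N2
Reagents that add atoms: benzyl bromide, BrCc1ccccc1
Why: Williamson ether synthesis, in which both phenoxides formed with K2CO3 displace bromide from benzyl bromide while the allyl group is inert to the mild base; no stereocentre is involved.

**Step 2**
Reactants: 3 4-allyl-1,2-bis(benzyloxy)benzene; 4 trichloroacetyl chloride
Product: 6 3-[3,4-bis(benzyloxy)benzyl]-2,2-dichlorocyclobutan-1-one (racemic), via dichloroketene 5 (not isolated)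
Conditions: Cl3CCOCl, Zn (activated dust), POCl3, Et2O, 25 °C → reflux
Reagents that add atoms: trichloroacetyl chloride, ClC(=O)C(Cl)(Cl)Cl
Why: Thermal [2+2] ketene–alkene cycloaddition, in which dichloroketene made by zinc dechlorination of the acid chloride adds to the terminal alkene with its carbonyl carbon bonding to the terminal CH2 (POCl3 ties up ZnCl2); the one stereocentre formed is racemic and ceases to be stereogenic after step 3.

**Step 3**
Reactants: 6 3-[3,4-bis(benzyloxy)benzyl]-2,2-dichlorocyclobutan-1-one
Product: 7 3-[3,4-bis(benzyloxy)benzyl]cyclobutan-1-one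
Conditions: Zn dust, AcOH, 25 → 60 °C
Reagents that add atoms: none
Why: Reductive dehalogenation of an α,α-dichloro ketone by zinc in acetic acid (zinc enolates protonated by the solvent) should leave the benzyl ethers and the four-membered ring intact and give the achiral, prochiral ketone.

**Step 4**
Reactants: 7 3-[3,4-bis(benzyloxy)benzyl]cyclobutan-1-one; 8 3-chloroperoxybenzoic acid (mCPBA)
Product: 10 (R)-4-[3,4-bis(benzyloxy)benzyl]dihydrofuran-2(3H)-one, via Criegee adduct 9 (not isolated)
Conditions: Sc(OTf)3 (5 mol %), C2-symmetric N,N'-dioxide ligand (two pipecolic acid 2,4,6-triisopropylanilide units joined at nitrogen by a propane-1,3-diyl chain, both nitrogens as N-oxides; 5 mol %), mCPBA added slowly, EtOAc, −20 °C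
Reagents that add atoms: 3-chloroperoxybenzoic acid (mCPBA), O=C(OO)c1cccc(Cl)c1
Why: The scandium complex binds the ketone of 7 and mCPBA adds to it to give the tetrahedral Criegee adduct 9, in which the ring CH2–C bond antiperiplanar to the peroxide O–O bond shifts from carbon to oxygen as 3-chlorobenzoate leaves; this is the catalytic asymmetric Baeyer–Villiger desymmetrization known for 3-substituted cyclobutanones, 3-benzyl ones included. The γ-butyrolactone is closed by ring expansion of the four-membered ring (a 1,2-shift that forms O1–C5), not by a cyclization, and release of cyclobutanone strain lets it run at −20 °C. No bond to C4 is made or broken: C4 becomes stereogenic only because one of the two enantiotopic CH2 arms migrates, and the chiral pocket of the scandium–N,N'-dioxide complex decides which one by fixing the conformation of the bound Criegee adduct so that only one arm can align with the O–O bond. Both candidate migrating groups are primary CH2, so there is no regiochemical question; the step needs only enantiotopic group selectivity and chemoselectivity for the ketone. Chemoselectivity is secured by the far higher reactivity of the strained, Lewis-acid-activated carbonyl compared with the alkoxyarenes (no alkene, amine or sulfide is present), and slow peracid addition at low temperature keeps the uncatalysed racemic pathway minor.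

**Step 5**
Reactants: 10 (R)-4-[3,4-bis(benzyloxy)benzyl]dihydrofuran-2(3H)-one; 11 3,4-dimethoxybenzyl bromide
Product: 13 (3R,4R)-4-[3,4-bis(benzyloxy)benzyl]-3-(3,4-dimethoxybenzyl)dihydrofuran-2(3H)-one, via lithium enolate 12 (not isolated)
Conditions: LiN(SiMe3)2 (1.05 equiv), THF, −78 °C; then 3,4-(MeO)2C6H3CH2Br, DMPU, −78 → −40 °C
Reagents that add atoms: 3,4-dimethoxybenzyl bromide, COc1ccc(CBr)cc1OC
Why: Enolate alkylation of a β-substituted γ-butyrolactone, in which the benzylic bromide attacks the lithium enolate on the face opposite the C4 benzyl group (1,2-induction), setting C3 as R and trans to C4; C4 is not acidic and is untouched.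

**Step 6**
Reactants: 13 (3R,4R)-4-[3,4-bis(benzyloxy)benzyl]-3-(3,4-dimethoxybenzyl)dihydrofuran-2(3H)-one
Product: 14 (3R,4R)-4-(3,4-dihydroxybenzyl)-3-(3,4-dimethoxybenzyl)dihydrofuran-2(3H)-one
Conditions: H2 (1 atm), 10% Pd/C, EtOAc–MeOH, 25 °C; work-up under N2
Reagents that add atoms: none
Why: Catalytic hydrogenolysis of benzyl aryl ethers over palladium on carbon cleaves only the two O–CH2Ph bonds, while the methyl ethers, the lactone and both stereocentres (neither bears a benzylic C–O bond) are unaffected.

**Compound list**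
1 | 4-allylbenzene-1,2-diol | C=CCc1ccc(O)c(O)c1 | starting material
2 | benzyl bromide | BrCc1ccccc1 | starting material
3 | 4-allyl-1,2-bis(benzyloxy)benzene | C=CCc1ccc(OCc2ccccc2)c(OCc2ccccc2)c1 | intermediate
4 | trichloroacetyl chloride | ClC(=O)C(Cl)(Cl)Cl | starting material
5 | dichloroketene (not isolated) | ClC(Cl)=C=O | intermediate
6 | 3-[3,4-bis(benzyloxy)benzyl]-2,2-dichlorocyclobutan-1-one (racemic) | O=C1CC(Cc2ccc(OCc3ccccc3)c(OCc3ccccc3)c2)C1(Cl)Cl | intermediate
7 | 3-[3,4-bis(benzyloxy)benzyl]cyclobutan-1-one | O=C1CC(Cc2ccc(OCc3ccccc3)c(OCc3ccccc3)c2)C1 | intermediate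
8 | 3-chloroperoxybenzoic acid (mCPBA) | O=C(OO)c1cccc(Cl)c1 | starting material
9 | Criegee adduct, 3-[3,4-bis(benzyloxy)benzyl]-1-hydroxycyclobutyl 3-chloroperoxybenzoate (not isolated) | OC1(OOC(=O)c2cccc(Cl)c2)CC(Cc2ccc(OCc3ccccc3)c(OCc3ccccc3)c2)C1 | intermediate
10 | (R)-4-[3,4-bis(benzyloxy)benzyl]dihydrofuran-2(3H)-one | O=C1C[C@@H](Cc2ccc(OCc3ccccc3)c(OCc3ccccc3)c2)CO1 | intermediate
11 | 3,4-dimethoxybenzyl bromide | COc1ccc(CBr)cc1OC | starting material
12 | lithium enolate of 10, lithium (R)-3-[3,4-bis(benzyloxy)benzyl]-2,3-dihydrofuran-5-olate (not isolated) | [Li]OC1=C[C@@H](Cc2ccc(OCc3ccccc3)c(OCc3ccccc3)c2)CO1 | intermediate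
13 | (3R,4R)-4-[3,4-bis(benzyloxy)benzyl]-3-(3,4-dimethoxybenzyl)dihydrofuran-2(3H)-one | COc1ccc(C[C@H]2C(=O)OC[C@@H]2Cc2ccc(OCc3ccccc3)c(OCc3ccccc3)c2)cc1OC | intermediate
14 | (3R,4R)-4-(3,4-dihydroxybenzyl)-3-(3,4-dimethoxybenzyl)dihydrofuran-2(3H)-one | COc1ccc(C[C@H]2C(=O)OC[C@@H]2Cc2ccc(O)c(O)c2)cc1OC | target

**Total step count:** 6. **Longest linear sequence:** 6 steps (1 → 3 → 6 → 7 → 10 → 13 → 14).

**Steps most likely to fail**

1. Step 4. The catalyst may discriminate the two enantiotopic methylene groups incompletely, since the remote benzyl group gives no substrate bias, and uncatalysed peracid oxidation of the strained ketone may compete; both would lower the enantiomeric purity. The fallback sets the stereocentre with a chiral oxazolidinone auxiliary, sets out from alkene 3 and comes back at lactone 10. Hydroboration–oxidation of 3 (9-BBN, THF; then NaOH, H2O2) should give 3-[3,4-bis(benzyloxy)phenyl]propan-1-ol F1. Oxidation with TEMPO and PhI(OAc)2 in MeCN–H2O should give 3-[3,4-bis(benzyloxy)phenyl]propanoic acid F2. Its pivaloyl mixed anhydride (t-BuCOCl, Et3N, THF, −20 °C) acylates lithiated (S)-4-benzyl-2-oxazolidinone to give (S)-4-benzyl-3-{3-[3,4-bis(benzyloxy)phenyl]propanoyl}oxazolidin-2-one F3. The sodium Z-enolate (NaN(SiMe3)2, THF, −78 °C) is alkylated by tert-butyl bromoacetate on the face away from the auxiliary benzyl group, giving tert-butyl (R)-3-{[(S)-4-benzyl-2-oxooxazolidin-3-yl]carbonyl}-4-[3,4-bis(benzyloxy)phenyl]butanoate F4. LiBH4 (THF, 0 °C) removes the auxiliary reductively to give tert-butyl (R)-4-[3,4-bis(benzyloxy)phenyl]-3-(hydroxymethyl)butanoate F5. Catalytic TsOH in toluene at 80 °C closes F5 to 10, and steps 5 and 6 follow unchanged.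

2. Step 2. Cycloaddition to the unactivated monosubstituted alkene may be slow, so that ketene oligomerization and ZnCl2-promoted damage (benzyl ether cleavage, migration of the double bond into conjugation with the arene) consume the material. The fallback replaces the ketene/dechlorination pair by a keteniminium [2+2] cycloaddition, sets out from alkene 3 and comes back at cyclobutanone 7, bypassing 6. N,N-Dimethylacetamide, Tf2O and 2,4,6-collidine in refluxing 1,2-dichloroethane generate the keteniminium ion, which adds to 3 to give N-{3-[3,4-bis(benzyloxy)benzyl]cyclobutylidene}-N-methylmethanaminium trifluoromethanesulfonate F6. Hydrolysis with aqueous NaHCO3 should give 7.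

3. Step 5. Proton transfer between the product and unreacted enolate may lead to double alkylation, facial selectivity at C3 may be incomplete, and the electron-rich benzylic bromide may decompose before it reacts. The fallback introduces the C3 substituent by aldol addition and reductive removal of the carbinol oxygen, sets out from lactone 10 and comes back at target 14, bypassing 13. The lithium enolate of 10 (LiN(SiMe3)2, THF, −78 °C) adds to 3,4-dimethoxybenzaldehyde anti to the C4 substituent to give (3S,4R)-4-[3,4-bis(benzyloxy)benzyl]-3-[(3,4-dimethoxyphenyl)(hydroxy)methyl]dihydrofuran-2(3H)-one F7 as a mixture of carbinol epimers; the descriptor at C3 changes only because of the priority of the new CH(OH) group. Hydrogenolysis (H2, 10% Pd/C, AcOH, trace HClO4, 25 °C) should remove the activated benzylic hydroxyl group and both benzyl ethers in one operation and give 14.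

**Further compounds**
F1 | step 4 | 3-[3,4-bis(benzyloxy)phenyl]propan-1-ol | OCCCc1ccc(OCc2ccccc2)c(OCc2ccccc2)c1
F2 | step 4 | 3-[3,4-bis(benzyloxy)phenyl]propanoic acid | OC(=O)CCc1ccc(OCc2ccccc2)c(OCc2ccccc2)c1
F3 | step 4 | (S)-4-benzyl-3-{3-[3,4-bis(benzyloxy)phenyl]propanoyl}oxazolidin-2-one | O=C(CCc1ccc(OCc2ccccc2)c(OCc2ccccc2)c1)N1[C@@H](Cc2ccccc2)COC1=O
F4 | step 4 | tert-butyl (R)-3-{[(S)-4-benzyl-2-oxooxazolidin-3-yl]carbonyl}-4-[3,4-bis(benzyloxy)phenyl]butanoate | CC(C)(C)OC(=O)C[C@@H](Cc1ccc(OCc2ccccc2)c(OCc2ccccc2)c1)C(=O)N1[C@@H](Cc2ccccc2)COC1=O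
F5 | step 4 | tert-butyl (R)-4-[3,4-bis(benzyloxy)phenyl]-3-(hydroxymethyl)butanoate | CC(C)(C)OC(=O)C[C@@H](Cc1ccc(OCc2ccccc2)c(OCc2ccccc2)c1)CO
F6 | step 2 | N-{3-[3,4-bis(benzyloxy)benzyl]cyclobutylidene}-N-methylmethanaminium trifluoromethanesulfonate | C[N+](C)=C1CC(Cc2ccc(OCc3ccccc3)c(OCc3ccccc3)c2)C1.[O-]S(=O)(=O)C(F)(F)F
F7 | step 5 | (3S,4R)-4-[3,4-bis(benzyloxy)benzyl]-3-[(3,4-dimethoxyphenyl)(hydroxy)methyl]dihydrofuran-2(3H)-one (carbinol epimers) | COc1ccc(C(O)[C@H]2C(=O)OC[C@@H]2Cc2ccc(OCc3ccccc3)c(OCc3ccccc3)c2)cc1OC
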